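**Plan**

- Rings are lettered A to E from the 3,5-dihydroxyphenoxy end, and atom 1 of each ring is the carbon bonded to the ether oxygen coming from the preceding ring (A1 carries the oxygen to B). The links are A1–O–B1, B6–O–C1, C4–O–D1 and D6–O–E1.
- Retrosynthesis: the eleven O–CH3 bonds go last, then the O–C4 bond (D1 phenol plus ring C bromide). Ring E is then cut at E2–E3 and E5–E6 into an aryloxymalonyl three-carbon unit (E2, E1, E6) and dimethyl 3-oxopentanedioate (E3, E4, E5).
- This cut is open because ring E is a phloroglucinol: E1 carries the ether oxygen and lies between hydroxylated E2 and E6 and para to hydroxylated E4, while E3 and E5 are CH and can carry, then lose, ester groups. The crowded D6–O–E1 bond thus becomes an sp3 C–O bond made by alkylating a phenol with bromomalonate.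
- The A–B–C bromide is cut at O–A1 (arylboronic acid), at B1–O (formyl to hydroxyl) and at O–B6 (fluoride displacement).
- Forward: ring D phenol, then the aryloxymalonyl chloride, then ring E, then the D–E phenol. Separately, ring C phenol plus ring B fluoroaldehyde, then the B1 phenol, then ring A. Last come the union of the two fragments and global demethylation.
- Stereochemistry: the target is achiral. The one stereocentre on the way (the malonyl carbon of 9, 10 and 12, racemic) becomes aromatic carbon E1.

Key step: step 8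

Assumption: 2-fluoro-4,6-dimethoxybenzaldehyde is taken as a purchasable building block; if it must be made, Vilsmeier formylation of 1-fluoro-3,5-dimethoxybenzene supplies it.

**Route**

Step 1
Reactants: 1 2-hydroxy-4,6-dimethoxybenzaldehyde
Product: 2 2-(allyloxy)-4,6-dimethoxybenzaldehyde
Conditions: allyl bromide, K2CO3, DMF, 50 °C
Reagents that add atoms: allyl bromide, C=CCBr
Why: Williamson O-alkylation of the phenoxide; the allyl group masks the future D6 oxygen and can later be removed without touching a benzyl ether.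

Step 2
Reactants: 2 2-(allyloxy)-4,6-dimethoxybenzaldehyde
Product: 4 2-(allyloxy)-4,6-dimethoxyphenol, via aryl formate 3 (not isolated)
Conditions: H2O2 (30% aq.), H2SO4 (cat.), MeOH, 0 °C to rt
Reagents that add atoms: hydrogen peroxide, OO
Why: Dakin-type (Baeyer–Villiger) oxidation in which the electron-rich trialkoxyaryl group migrates to oxygen and the formate is methanolysed in the same pot, while acid/peroxide leaves the allyl double bond alone.

Step 3
Reactants: 4 2-(allyloxy)-4,6-dimethoxyphenol
Product: 5 1-(allyloxy)-2-(benzyloxy)-3,5-dimethoxybenzene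
Conditions: BnBr, K2CO3, DMF, rt
Reagents that add atoms: benzyl bromide, BrCc1ccccc1
Why: Williamson benzylation of the new D1 phenol, which must stay masked until the fragment union.

Step 4
Reactants: 5 1-(allyloxy)-2-(benzyloxy)-3,5-dimethoxybenzene
Product: 6 2-(benzyloxy)-3,5-dimethoxyphenol
Conditions: Pd(PPh3)4 (cat.), morpholine, THF, rt
Reagents that add atoms: none
Why: Tsuji–Trost deallylation, in which zerovalent palladium ionises the aryl allyl ether to a π-allyl complex that morpholine captures; benzyl and methyl ethers are inert.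

Step 5
Reactants: 6 2-(benzyloxy)-3,5-dimethoxyphenol; 7 dimethyl bromomalonate
Product: 8 dimethyl 2-(2-benzyloxy-3,5-dimethoxyphenoxy)malonate
Conditions: K2CO3, acetone, rt to 50 °C
Reagents that add atoms: none
Why: SN2 O-alkylation of the phenoxide by the doubly activated secondary bromide, the standard way to aryloxymalonates, which makes the future D6–O–E1 bond at an sp3 carbon.

Step 6
Reactants: 8 dimethyl 2-(2-benzyloxy-3,5-dimethoxyphenoxy)malonate
Product: 9 2-(2-benzyloxy-3,5-dimethoxyphenoxy)-3-methoxy-3-oxopropanoic acid (racemic)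
Conditions: KOH (1.0 equiv), THF/MeOH/H2O, 0 °C; cold dil. HCl
Reagents that add atoms: potassium hydroxide, [K+].[OH-]
Why: selective monosaponification of a symmetric malonic diester, where the first carboxylate formed shuts down hydrolysis of the second ester.

Step 7
Reactants: 9 2-(2-benzyloxy-3,5-dimethoxyphenoxy)-3-methoxy-3-oxopropanoic acid
Product: 10 methyl 2-(2-benzyloxy-3,5-dimethoxyphenoxy)-3-chloro-3-oxopropanoate (racemic, used crude)
Conditions: (COCl)2 (1.1 equiv), DMF (cat.), CH2Cl2, 0 °C to rt; evaporation
Reagents that add atoms: oxalyl chloride, O=C(Cl)C(Cl)=O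
Why: acid chloride formation through the chloroiminium species under Lewis-acid-free conditions, under which the electron-rich ring D is not acylated.

Step 8
Reactants: 10 methyl 2-(2-benzyloxy-3,5-dimethoxyphenoxy)-3-chloro-3-oxopropanoate; 11 dimethyl 3-oxopentanedioate
Product: 13 dimethyl 5-(2-benzyloxy-3,5-dimethoxyphenoxy)-2,4,6-trihydroxyisophthalate, via diketo triester 12 (not isolated)
Conditions: 11 (1.2 equiv), MgCl2 (1.2 equiv), pyridine (2.5 equiv), CH2Cl2, 0 °C; slow addition of 10, rt; then NaOMe (5 equiv), MeOH, 60 °C; aq. HCl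
Reagents that add atoms: none
Why: MgCl2/pyridine turns 11 into its chelated magnesium enolate, which is C-acylated by 10 (directly or through the ketene that 10 gives by E1cB loss of chloride) to form the first ring bond (E2–E3) and the diketo triester 12; methoxide then deprotonates the remaining CH2 of the ketodiester part, and this carbon attacks the methyl ester of the former malonyl unit in a Dieckmann condensation (6-exo-trig acyl substitution) that forms E5–E6 and closes ring E, after which loss of methanol and enolisation of the cyclohexanetrione give the aromatic ring as its phenoxide. The closest known reactions are the MgCl2/amine C-acylation of β-keto ester enolates with acid chlorides, the base-induced Claisen cyclisation of open-chain polyketo esters to phloroglucinol carboxylates, and the classical condensation of malonic with acetonedicarboxylic esters to trihydroxyisophthalates. No stereocentre is created, and the racemic centre of 10 becomes the sp2 carbon E1. C- over O-acylation is secured by magnesium chelation, and any pyranone formed by O-cyclisation, like the non-aromatisable ring that closure through the aryloxy-bearing carbon would give, reopens under methoxide, so material drains into the aromatic product, the only irreversible outcome. The chloride replaces a second methyl ester because deprotonation of the acidic aryloxymalonyl C–H then releases a reactive ketene instead of parking the electrophile as an inert enolate, and because 11 is consumed as its magnesium enolate before methoxide is added, its self-condensation is held back.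

Step 9
Reactants: 13 dimethyl 5-(2-benzyloxy-3,5-dimethoxyphenoxy)-2,4,6-trihydroxyisophthalate
Product: 15 2-(2-benzyloxy-3,5-dimethoxyphenoxy)benzene-1,3,5-triol, via isophthalic diacid 14 (not isolated)
Conditions: NaOH (2 M aq., degassed), 100 °C, Ar; then HCl to pH 1, 70 °C
Reagents that add atoms: none
Why: saponification followed by protodecarboxylation, which is easy for 2,4,6-trihydroxybenzoic acids because ipso-protonation of the phloroglucinol ring gives a β-keto acid.

Step 10
Reactants: 15 2-(2-benzyloxy-3,5-dimethoxyphenoxy)benzene-1,3,5-triol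
Product: 16 2-(benzyloxy)-1,5-dimethoxy-3-(2,4,6-trimethoxyphenoxy)benzene
Conditions: Me2SO4, K2CO3, acetone, reflux
Reagents that add atoms: dimethyl sulfate, COS(=O)(=O)OC
Why: Williamson O-methylation, for which the hard sulfate electrophile with carbonate in acetone favours O- over C-methylation of the phloroglucinol nucleus.

Step 11
Reactants: 16 2-(benzyloxy)-1,5-dimethoxy-3-(2,4,6-trimethoxyphenoxy)benzene
Product: 17 2,4-dimethoxy-6-(2,4,6-trimethoxyphenoxy)phenol
Conditions: H2 (1 atm), 10% Pd/C, EtOAc/MeOH, rt
Reagents that add atoms: none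
Why: hydrogenolysis of the benzyl ether frees the D1 hydroxyl while methyl and diaryl ethers are untouched.

Step 12
Reactants: 18 4-bromo-2,6-dimethoxyphenol; 19 2-fluoro-4,6-dimethoxybenzaldehyde
Product: 20 2-(4-bromo-2,6-dimethoxyphenoxy)-4,6-dimethoxybenzaldehyde
Conditions: K2CO3, DMF, 120 °C
Reagents that add atoms: none
Why: SNAr displacement of the fluoride ortho to the formyl group, whose two methoxy groups sit meta to the attacked carbon and do not deactivate it, while the unactivated bromide of 18 is inert.

Step 13
Reactants: 20 2-(4-bromo-2,6-dimethoxyphenoxy)-4,6-dimethoxybenzaldehyde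
Product: 22 2-(4-bromo-2,6-dimethoxyphenoxy)-4,6-dimethoxyphenol, via aryl formate 21 (not isolated)
Conditions: H2O2 (30% aq.), H2SO4 (cat.), MeOH, 0 °C to rt
Reagents that add atoms: hydrogen peroxide, OO
Why: Dakin-type oxidation as in step 2, turning the activating formyl group into the B1 hydroxyl.

Step 14
Reactants: 22 2-(4-bromo-2,6-dimethoxyphenoxy)-4,6-dimethoxyphenol; 23 3,5-dimethoxyphenylboronic acid
Product: 24 5-bromo-2-[2-(3,5-dimethoxyphenoxy)-3,5-dimethoxyphenoxy]-1,3-dimethoxybenzene
Conditions: Cu(OAc)2 (1.5 equiv), pyridine, 4 Å MS, CH2Cl2, dry air, rt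
Reagents that add atoms: none
Why: Chan–Lam oxidative O-arylation, which runs at room temperature, is known for di-ortho-substituted halophenols and leaves the aryl bromide for the next coupling.

Step 15
Reactants: 17 2,4-dimethoxy-6-(2,4,6-trimethoxyphenoxy)phenol; 24 5-bromo-2-[2-(3,5-dimethoxyphenoxy)-3,5-dimethoxyphenoxy]-1,3-dimethoxybenzene
Product: 25 5-[2,4-dimethoxy-6-(2,4,6-trimethoxyphenoxy)phenoxy]-2-[2-(3,5-dimethoxyphenoxy)-3,5-dimethoxyphenoxy]-1,3-dimethoxybenzene
Conditions: CuI (10 mol %), picolinic acid (20 mol %), K3PO4, DMSO, 100 °C, Ar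
Reagents that add atoms: none
Why: Ullmann-type copper-catalysed diaryl ether synthesis, where the bromide at C4 is flanked only by hydrogens so the crowding lies on the phenol alone, which the picolinic acid system tolerates.

Step 16
Reactants: 25 the undecamethyl ether
Product: 26 5-[2,4-dihydroxy-6-(2,4,6-trihydroxyphenoxy)phenoxy]-2-[2-(3,5-dihydroxyphenoxy)-3,5-dihydroxyphenoxy]benzene-1,3-diol (CNP0018313.0)
Conditions: BBr3 (35 equiv), CH2Cl2, −78 °C to rt; then H2O, 0 °C; degassed work-up, reversed-phase chromatography
Reagents that add atoms: none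
Why: Lewis-acid demethylation in which bromide attacks each boron-activated O–CH3 group by SN2, while the four diaryl ether links offer no sp3 carbon and survive.

**Compound list**

1 | 2-hydroxy-4,6-dimethoxybenzaldehyde | COc1cc(O)c(C=O)c(OC)c1 | starting material
2 | 2-(allyloxy)-4,6-dimethoxybenzaldehyde | COc1cc(OCC=C)c(C=O)c(OC)c1 | intermediate
3 | 2-(allyloxy)-4,6-dimethoxyphenyl formate | COc1cc(OCC=C)c(OC=O)c(OC)c1 | intermediate
4 | 2-(allyloxy)-4,6-dimethoxyphenol | COc1cc(OCC=C)c(O)c(OC)c1 | intermediate
5 | 1-(allyloxy)-2-(benzyloxy)-3,5-dimethoxybenzene | COc1cc(OCC=C)c(OCc2ccccc2)c(OC)c1 | intermediate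
6 | 2-(benzyloxy)-3,5-dimethoxyphenol | COc1cc(O)c(OCc2ccccc2)c(OC)c1 | intermediate
7 | dimethyl bromomalonate | COC(=O)C(Br)C(=O)OC | starting material
8 | dimethyl 2-(2-benzyloxy-3,5-dimethoxyphenoxy)malonate | COC(=O)C(Oc1cc(OC)cc(OC)c1OCc1ccccc1)C(=O)OC | intermediate
9 | 2-(2-benzyloxy-3,5-dimethoxyphenoxy)-3-methoxy-3-oxopropanoic acid (racemic) | COC(=O)C(Oc1cc(OC)cc(OC)c1OCc1ccccc1)C(=O)O | intermediate
10 | methyl 2-(2-benzyloxy-3,5-dimethoxyphenoxy)-3-chloro-3-oxopropanoate (racemic) | COC(=O)C(Oc1cc(OC)cc(OC)c1OCc1ccccc1)C(Cl)=O | intermediate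
11 | dimethyl 3-oxopentanedioate | COC(=O)CC(=O)CC(=O)OC | starting material
12 | dimethyl 2-(2-benzyloxy-3,5-dimethoxyphenoxy)-4-(methoxycarbonyl)-3,5-dioxoheptanedioate (stereoisomer and tautomer mixture) | COC(=O)CC(=O)C(C(=O)OC)C(=O)C(Oc1cc(OC)cc(OC)c1OCc1ccccc1)C(=O)OC | intermediate
13 | dimethyl 5-(2-benzyloxy-3,5-dimethoxyphenoxy)-2,4,6-trihydroxyisophthalate | COC(=O)c1c(O)c(C(=O)OC)c(O)c(Oc2cc(OC)cc(OC)c2OCc2ccccc2)c1O | intermediate
14 | 5-(2-benzyloxy-3,5-dimethoxyphenoxy)-2,4,6-trihydroxyisophthalic acid | OC(=O)c1c(O)c(C(=O)O)c(O)c(Oc2cc(OC)cc(OC)c2OCc2ccccc2)c1O | intermediate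
15 | 2-(2-benzyloxy-3,5-dimethoxyphenoxy)benzene-1,3,5-triol | Oc1cc(O)c(Oc2cc(OC)cc(OC)c2OCc2ccccc2)c(O)c1 | intermediate
16 | 2-(benzyloxy)-1,5-dimethoxy-3-(2,4,6-trimethoxyphenoxy)benzene | COc1cc(OC)c(Oc2cc(OC)cc(OC)c2OCc2ccccc2)c(OC)c1 | intermediate
17 | 2,4-dimethoxy-6-(2,4,6-trimethoxyphenoxy)phenol | COc1cc(OC)c(Oc2cc(OC)cc(OC)c2O)c(OC)c1 | intermediate
18 | 4-bromo-2,6-dimethoxyphenol | COc1cc(Br)cc(OC)c1O | starting material
19 | 2-fluoro-4,6-dimethoxybenzaldehyde | COc1cc(F)c(C=O)c(OC)c1 | starting material
20 | 2-(4-bromo-2,6-dimethoxyphenoxy)-4,6-dimethoxybenzaldehyde | COc1cc(Oc2c(OC)cc(Br)cc2OC)c(C=O)c(OC)c1 | intermediate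
21 | 2-(4-bromo-2,6-dimethoxyphenoxy)-4,6-dimethoxyphenyl formate | COc1cc(Oc2c(OC)cc(Br)cc2OC)c(OC=O)c(OC)c1 | intermediate
22 | 2-(4-bromo-2,6-dimethoxyphenoxy)-4,6-dimethoxyphenol | COc1cc(Oc2c(OC)cc(Br)cc2OC)c(O)c(OC)c1 | intermediate
23 | 3,5-dimethoxyphenylboronic acid | COc1cc(OC)cc(B(O)O)c1 | starting material
24 | 5-bromo-2-[2-(3,5-dimethoxyphenoxy)-3,5-dimethoxyphenoxy]-1,3-dimethoxybenzene | COc1cc(OC)cc(Oc2c(OC)cc(OC)cc2Oc2c(OC)cc(Br)cc2OC)c1 | intermediate
25 | 5-[2,4-dimethoxy-6-(2,4,6-trimethoxyphenoxy)phenoxy]-2-[2-(3,5-dimethoxyphenoxy)-3,5-dimethoxyphenoxy]-1,3-dimethoxybenzene | COc1cc(OC)cc(Oc2c(OC)cc(OC)cc2Oc2c(OC)cc(Oc3c(OC)cc(OC)cc3Oc3c(OC)cc(OC)cc3OC)cc2OC)c1 | intermediate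
26 | 5-[2,4-dihydroxy-6-(2,4,6-trihydroxyphenoxy)phenoxy]-2-[2-(3,5-dihydroxyphenoxy)-3,5-dihydroxyphenoxy]benzene-1,3-diol | Oc1cc(O)cc(Oc2c(O)cc(O)cc2Oc2c(O)cc(Oc3c(O)cc(O)cc3Oc3c(O)cc(O)cc3O)cc2O)c1 | target

**Step count and risks**

Total step count: 16. Longest linear sequence: 13 (steps 1 to 11, then 15 and 16); the A–B–C branch (steps 12 to 14) joins at step 15.

Steps most likely to fail:

1. Step 8. The ketodiester may condense with itself faster than it is acylated, the acid chloride may be lost through its ketene (dimerisation or attack on its own electron-rich ring), or methoxide may cleave the diketo triester by retro-Claisen reaction before the ring closes. The fallback gives up building ring E and buys it instead. It sets out from 19, which is heated with commercial 2,4,6-trimethoxyphenol (K2CO3, DMF, 120 °C) to give 2,4-dimethoxy-6-(2,4,6-trimethoxyphenoxy)benzaldehyde F1 by fluoride displacement. Oxidation with H2O2 and catalytic H2SO4 in MeOH then passes through 2,4-dimethoxy-6-(2,4,6-trimethoxyphenoxy)phenyl formate F2 and comes back to the route at 17.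

2. Step 15. Oxidative addition to the electron-rich bromide may be slow and the crowded, chelating phenoxide may bind copper poorly, so that hydrodebromination or recovered material results. The fallback reverses the handles and sets out from 24. Bromine–lithium exchange (n-BuLi, THF, −78 °C), B(OiPr)3 and aqueous acid should give [4-[2-(3,5-dimethoxyphenoxy)-3,5-dimethoxyphenoxy]-3,5-dimethoxyphenyl]boronic acid F3. This is joined to 17 under the oxidative conditions of step 14 (Cu(OAc)2, pyridine, 4 Å MS, CH2Cl2, air), for which step 14 is a close model, and comes back at 25.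

3. Step 14. Divalent copper and air may oxidise the very electron-rich, di-ortho-substituted phenol to quinoid material, or protodeboronation and homocoupling of 23 may outrun C–O bond formation. The fallback is a metal-free, non-oxidative arylation that sets out from 22. Commercial 1-iodo-3,5-dimethoxybenzene is converted in one pot (mCPBA, TsOH·H2O, MeCN; then 1,3,5-trimethoxybenzene) into (3,5-dimethoxyphenyl)(2,4,6-trimethoxyphenyl)iodonium tosylate F4. The phenoxide of 22 (K2CO3, MeCN, 50 °C) takes up only the dimethoxyphenyl group from this hypervalent iodine salt, the trimethoxyphenyl group being the non-transferred ligand, and the sequence comes back at 24.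

**Further compounds**

F1 | step 8 | 2,4-dimethoxy-6-(2,4,6-trimethoxyphenoxy)benzaldehyde | COc1cc(OC)c(Oc2cc(OC)cc(OC)c2C=O)c(OC)c1
F2 | step 8 | 2,4-dimethoxy-6-(2,4,6-trimethoxyphenoxy)phenyl formate | COc1cc(OC)c(Oc2cc(OC)cc(OC)c2OC=O)c(OC)c1
F3 | step 15 | [4-[2-(3,5-dimethoxyphenoxy)-3,5-dimethoxyphenoxy]-3,5-dimethoxyphenyl]boronic acid | COc1cc(OC)cc(Oc2c(OC)cc(OC)cc2Oc2c(OC)cc(B(O)O)cc2OC)c1
F4 | step 14 | (3,5-dimethoxyphenyl)(2,4,6-trimethoxyphenyl)iodonium 4-methylbenzenesulfonate | COc1cc(OC)cc([I+]c2c(OC)cc(OC)cc2OC)c1.Cc1ccc(cc1)S(=O)(=O)[O-]
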